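**Retrosynthetic overview**
1. The allylic alcohol comes from i-Bu2AlH reduction of an (E)-acrylate, itself made by Heck coupling of a bromo-benzodioxane with methyl acrylate; the side chain is built last, after all acid chemistry.
2. Both benzene rings are bought; the only ring made is the 1,4-dioxane ring, closed late by acid-mediated C–O bond formation between a benzylic carbinol and the ring B phenol.
3. The C-methyl group derives from the carboximide carbon of an aldol adduct (reduction, tosylation, hydride displacement).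
4. Key C–C disconnection between the aryl-bearing and methyl-bearing carbons: Evans boron glycolate aldol of an N-(aryloxyacetyl)oxazolidinone with 3,4,5-trimethoxybenzaldehyde, which sets the methyl-bearing stereocentre.
5. The aryloxyacetic acid comes from 5-bromo-o-vanillin (O-alkylation, Baeyer–Villiger, MOM protection), which fixes the ring B oxygen pattern unambiguously.

Assumption: the SMILES is read as the trans isomer with R configuration at both the aryl-bearing and the methyl-bearing ring carbon; 5-bromo-2-hydroxy-3-methoxybenzaldehyde is taken as a catalogue compound.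

**Route**

Step 1
Reactants: 1 5-bromo-2-hydroxy-3-methoxybenzaldehyde; 2 methyl bromoacetate
Product: 3 methyl 2-(4-bromo-2-formyl-6-methoxyphenoxy)acetate
Conditions: K2CO3, DMF, rt
Reagents that add atoms: none
Why: Williamson ether synthesis; the acidic salicylaldehyde-type phenoxide is alkylated by the reactive α-bromo ester at room temperature, below the temperature at which the product closes to a benzofuran by intramolecular aldol condensation.

Step 2
Reactants: 3 methyl 2-(4-bromo-2-formyl-6-methoxyphenoxy)acetate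
Product: 5 methyl 2-(4-bromo-2-hydroxy-6-methoxyphenoxy)acetate, via aryl formate 4 (not isolated)
Conditions: mCPBA, CH2Cl2, 0 °C to rt; aq. Na2S2O3/NaHCO3 wash; then K2CO3 (0.1 equiv), MeOH, 0 °C
Reagents that add atoms: m-chloroperoxybenzoic acid, OOC(=O)c1cccc(Cl)c1
Why: Baeyer–Villiger (Dakin-type) oxidation in which the ortho-alkoxy group drives aryl migration to the aryl formate, followed by base-catalysed methanolysis that frees the phenol and leaves the methyl ester as it is.

Step 3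
Reactants: 5 methyl 2-(4-bromo-2-hydroxy-6-methoxyphenoxy)acetate
Product: 6 methyl 2-[4-bromo-2-methoxy-6-(methoxymethoxy)phenoxy]acetate
Conditions: MOMCl, i-Pr2NEt, CH2Cl2, 0 °C to rt
Reagents that add atoms: chloromethyl methyl ether, COCCl
Why: O-alkylation of the phenol to a MOM acetal, a protecting group stable to base, boron triflate and hydride and removable later with acid without touching the aryl bromide.

Step 4
Reactants: 6 methyl 2-[4-bromo-2-methoxy-6-(methoxymethoxy)phenoxy]acetate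
Product: 7 2-[4-bromo-2-methoxy-6-(methoxymethoxy)phenoxy]acetic acid
Conditions: LiOH·H2O, THF/H2O, rt; then 1 M HCl to pH 3 at 0 °C
Reagents that add atoms: lithium hydroxide, [Li+].[OH-]
Why: Saponification of an unhindered methyl ester; the MOM acetal is stable to base and survives the brief cold acidification.

Step 5
Reactants: 7 2-[4-bromo-2-methoxy-6-(methoxymethoxy)phenoxy]acetic acid; 8 (S)-4-benzyloxazolidin-2-one
Product: 10 (S)-4-benzyl-3-{2-[4-bromo-2-methoxy-6-(methoxymethoxy)phenoxy]acetyl}oxazolidin-2-one, via mixed pivalic anhydride 9 (not isolated)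
Conditions: t-BuCOCl, Et3N, THF, −20 °C; then LiCl, 8, −20 °C to rt
Reagents that add atoms: none
Why: N-acylation through a mixed anhydride, in which the hindered pivaloyl carbonyl directs the LiCl/Et3N-activated oxazolidinone to the aryloxyacetyl carbonyl.

Step 6
Reactants: 10 (S)-4-benzyl-3-{2-[4-bromo-2-methoxy-6-(methoxymethoxy)phenoxy]acetyl}oxazolidin-2-one; 11 3,4,5-trimethoxybenzaldehyde
Product: 14 (S)-4-benzyl-3-{(2S,3R)-2-[4-bromo-2-methoxy-6-(methoxymethoxy)phenoxy]-3-hydroxy-3-(3,4,5-trimethoxyphenyl)propanoyl}oxazolidin-2-one, via (Z)-dibutylboron enolate 12 (not isolated), via dibutylboron aldolate 13 (not isolated)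
Conditions: Bu2BOTf, Et3N, CH2Cl2, −78 to 0 °C; 11, −78 to 0 °C; then pH 7 buffer, MeOH, 30% H2O2, 0 °C
Reagents that add atoms: none
Why: Evans syn glycolate aldol: the (Z)-boron enolate reacts through a dipole-minimised Zimmerman–Traxler chair on the face away from the benzyl group, giving the (2S,3R) syn adduct, so the aryloxy-bearing carbon (the methyl-bearing R centre of the target) is set by the auxiliary.

Step 7
Reactants: 14 (S)-4-benzyl-3-{(2S,3R)-2-[4-bromo-2-methoxy-6-(methoxymethoxy)phenoxy]-3-hydroxy-3-(3,4,5-trimethoxyphenyl)propanoyl}oxazolidin-2-one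
Product: 15 (1R,2R)-2-[4-bromo-2-methoxy-6-(methoxymethoxy)phenoxy]-1-(3,4,5-trimethoxyphenyl)propane-1,3-diol
Conditions: LiBH4, MeOH (2.5 equiv), THF, 0 °C
Reagents that add atoms: none
Why: Reductive cleavage of the N-acyl oxazolidinone at the exocyclic carbonyl under cold, weakly basic conditions that avoid retro-aldol and do not touch either stereocentre, the aryl bromide or the MOM ether.

Step 8
Reactants: 15 (1R,2R)-2-[4-bromo-2-methoxy-6-(methoxymethoxy)phenoxy]-1-(3,4,5-trimethoxyphenyl)propane-1,3-diol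
Product: 16 (2R,3R)-2-[4-bromo-2-methoxy-6-(methoxymethoxy)phenoxy]-3-hydroxy-3-(3,4,5-trimethoxyphenyl)propyl 4-methylbenzenesulfonate
Conditions: TsCl (1.15 equiv), Et3N, DMAP (cat.), CH2Cl2, 0 °C
Reagents that add atoms: p-toluenesulfonyl chloride, Cc1ccc(cc1)S(Cl)(=O)=O
Why: Chemoselective sulfonylation of the primary hydroxyl over the hindered secondary benzylic one.

Step 9
Reactants: 16 (2R,3R)-2-[4-bromo-2-methoxy-6-(methoxymethoxy)phenoxy]-3-hydroxy-3-(3,4,5-trimethoxyphenyl)propyl 4-methylbenzenesulfonate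
Product: 17 (1R,2R)-2-[4-bromo-2-methoxy-6-(methoxymethoxy)phenoxy]-1-(3,4,5-trimethoxyphenyl)propan-1-ol
Conditions: LiEt3BH (3.5 equiv), THF, 0 °C to rt
Reagents that add atoms: none
Why: SN2 hydride displacement of a primary tosylate, fast enough at 0 °C to outrun oxetane formation and to leave the aryl bromide alone; the ring B oxygen is still MOM-protected, so it cannot attack the tosylate.

Step 10
Reactants: 17 (1R,2R)-2-[4-bromo-2-methoxy-6-(methoxymethoxy)phenoxy]-1-(3,4,5-trimethoxyphenyl)propan-1-ol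
Product: 18 5-bromo-2-{[(1R,2R)-1-hydroxy-1-(3,4,5-trimethoxyphenyl)propan-2-yl]oxy}-3-methoxyphenol
Conditions: 3 M aq. HCl, THF, 45 °C
Reagents that add atoms: none
Why: Acid hydrolysis of the aryl MOM acetal in aqueous medium, where any benzylic ionisation only returns the carbinol or begins the ring closure that step 11 completes.

Step 11
Reactants: 18 5-bromo-2-{[(1R,2R)-1-hydroxy-1-(3,4,5-trimethoxyphenyl)propan-2-yl]oxy}-3-methoxyphenol
Product: 19 (2R,3R)-7-bromo-5-methoxy-3-methyl-2-(3,4,5-trimethoxyphenyl)-2,3-dihydro-1,4-benzodioxine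
Conditions: TsOH·H2O (0.2 equiv), toluene, 80 °C
Reagents that add atoms: none
Why: Acid-catalysed SN1 cyclodehydration: the phenol traps the trimethoxybenzylic cation in a reversible 6-ring closure, so the untouched methyl-bearing centre steers the aryl-bearing carbon to the diequatorial trans (2R,3R) isomer whichever carbinol epimer enters.

Step 12
Reactants: 19 (2R,3R)-7-bromo-5-methoxy-3-methyl-2-(3,4,5-trimethoxyphenyl)-2,3-dihydro-1,4-benzodioxine; 20 methyl acrylate
Product: 21 methyl (E)-3-[(2R,3R)-8-methoxy-2-methyl-3-(3,4,5-trimethoxyphenyl)-2,3-dihydro-1,4-benzodioxin-6-yl]prop-2-enoate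
Conditions: Pd(OAc)2 (5 mol %), P(o-tol)3 (12 mol %), Et3N, DMF, 100 °C
Reagents that add atoms: none
Why: Mizoroki–Heck reaction; syn carbopalladation then syn β-hydride elimination gives only the (E)-cinnamate, and the bromide is unhindered (two ortho hydrogens).

Step 13
Reactants: 21 methyl (E)-3-[(2R,3R)-8-methoxy-2-methyl-3-(3,4,5-trimethoxyphenyl)-2,3-dihydro-1,4-benzodioxin-6-yl]prop-2-enoate
Product: 22 (E)-3-[(2R,3R)-8-methoxy-2-methyl-3-(3,4,5-trimethoxyphenyl)-2,3-dihydro-1,4-benzodioxin-6-yl]prop-2-en-1-ol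
Conditions: i-Bu2AlH (2.5 equiv), CH2Cl2, −78 °C; aq. KNaC4H4O6 (potassium sodium tartrate) work-up
Reagents that add atoms: none
Why: 1,2-Reduction of the α,β-unsaturated ester with i-Bu2AlH gives the allylic alcohol without changing the alkene geometry or the ring stereocentres.

**Compound list**
1 | 5-bromo-2-hydroxy-3-methoxybenzaldehyde (5-bromo-o-vanillin) | COc1cc(Br)cc(C=O)c1O | starting material
2 | methyl bromoacetate | COC(=O)CBr | starting material
3 | methyl 2-(4-bromo-2-formyl-6-methoxyphenoxy)acetate | COC(=O)COc1c(OC)cc(Br)cc1C=O | intermediate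
4 | methyl 2-[4-bromo-2-(formyloxy)-6-methoxyphenoxy]acetate (aryl formate) | COC(=O)COc1c(OC)cc(Br)cc1OC=O | intermediate
5 | methyl 2-(4-bromo-2-hydroxy-6-methoxyphenoxy)acetate | COC(=O)COc1c(OC)cc(Br)cc1O | intermediate
6 | methyl 2-[4-bromo-2-methoxy-6-(methoxymethoxy)phenoxy]acetate | COC(=O)COc1c(OC)cc(Br)cc1OCOC | intermediate
7 | 2-[4-bromo-2-methoxy-6-(methoxymethoxy)phenoxy]acetic acid | OC(=O)COc1c(OC)cc(Br)cc1OCOC | intermediate
8 | (S)-4-benzyloxazolidin-2-one | O=C1N[C@@H](Cc2ccccc2)CO1 | starting material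
9 | 2-[4-bromo-2-methoxy-6-(methoxymethoxy)phenoxy]acetic pivalic anhydride (mixed pivalic anhydride) | CC(C)(C)C(=O)OC(=O)COc1c(OC)cc(Br)cc1OCOC | intermediate
10 | (S)-4-benzyl-3-{2-[4-bromo-2-methoxy-6-(methoxymethoxy)phenoxy]acetyl}oxazolidin-2-one | O=C1OC[C@H](Cc2ccccc2)N1C(=O)COc1c(OC)cc(Br)cc1OCOC | intermediate
11 | 3,4,5-trimethoxybenzaldehyde | COc1cc(C=O)cc(OC)c1OC | starting material
12 | (S)-4-benzyl-3-{(Z)-2-[4-bromo-2-methoxy-6-(methoxymethoxy)phenoxy]-1-[(dibutylboranyl)oxy]ethenyl}oxazolidin-2-one ((Z)-dibutylboron enolate) | CCCCB(CCCC)O/C(=C\Oc1c(OC)cc(Br)cc1OCOC)N1C(=O)OC[C@@H]1Cc1ccccc1 | intermediate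
13 | (S)-4-benzyl-3-{(2S,3R)-2-[4-bromo-2-methoxy-6-(methoxymethoxy)phenoxy]-3-[(dibutylboranyl)oxy]-3-(3,4,5-trimethoxyphenyl)propanoyl}oxazolidin-2-one (dibutylboron aldolate) | O=C1OC[C@H](Cc2ccccc2)N1C(=O)[C@@H](Oc1c(OC)cc(Br)cc1OCOC)[C@H](OB(CCCC)CCCC)c1cc(OC)c(OC)c(OC)c1 | intermediate
14 | (S)-4-benzyl-3-{(2S,3R)-2-[4-bromo-2-methoxy-6-(methoxymethoxy)phenoxy]-3-hydroxy-3-(3,4,5-trimethoxyphenyl)propanoyl}oxazolidin-2-one | O=C1OC[C@H](Cc2ccccc2)N1C(=O)[C@@H](Oc1c(OC)cc(Br)cc1OCOC)[C@H](O)c1cc(OC)c(OC)c(OC)c1 | intermediate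
15 | (1R,2R)-2-[4-bromo-2-methoxy-6-(methoxymethoxy)phenoxy]-1-(3,4,5-trimethoxyphenyl)propane-1,3-diol | COc1cc([C@@H](O)[C@@H](CO)Oc2c(OC)cc(Br)cc2OCOC)cc(OC)c1OC | intermediate
16 | (2R,3R)-2-[4-bromo-2-methoxy-6-(methoxymethoxy)phenoxy]-3-hydroxy-3-(3,4,5-trimethoxyphenyl)propyl 4-methylbenzenesulfonate | COc1cc([C@@H](O)[C@@H](COS(=O)(=O)c2ccc(C)cc2)Oc2c(OC)cc(Br)cc2OCOC)cc(OC)c1OC | intermediate
17 | (1R,2R)-2-[4-bromo-2-methoxy-6-(methoxymethoxy)phenoxy]-1-(3,4,5-trimethoxyphenyl)propan-1-ol | COc1cc([C@@H](O)[C@@H](C)Oc2c(OC)cc(Br)cc2OCOC)cc(OC)c1OC | intermediate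
18 | 5-bromo-2-{[(1R,2R)-1-hydroxy-1-(3,4,5-trimethoxyphenyl)propan-2-yl]oxy}-3-methoxyphenol | COc1cc([C@@H](O)[C@@H](C)Oc2c(OC)cc(Br)cc2O)cc(OC)c1OC | intermediate
19 | (2R,3R)-7-bromo-5-methoxy-3-methyl-2-(3,4,5-trimethoxyphenyl)-2,3-dihydro-1,4-benzodioxine | COc1cc([C@H]2Oc3cc(Br)cc(OC)c3O[C@@H]2C)cc(OC)c1OC | intermediate
20 | methyl acrylate | COC(=O)C=C | starting material
21 | methyl (E)-3-[(2R,3R)-8-methoxy-2-methyl-3-(3,4,5-trimethoxyphenyl)-2,3-dihydro-1,4-benzodioxin-6-yl]prop-2-enoate | COc1cc([C@H]2Oc3cc(/C=C/C(=O)OC)cc(OC)c3O[C@@H]2C)cc(OC)c1OC | intermediate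
22 | (E)-3-[(2R,3R)-8-methoxy-2-methyl-3-(3,4,5-trimethoxyphenyl)-2,3-dihydro-1,4-benzodioxin-6-yl]prop-2-en-1-ol | COc1cc([C@H]2Oc3cc(/C=C/CO)cc(OC)c3O[C@@H]2C)cc(OC)c1OC | target

**Totals**
Total step count: 13. Longest linear sequence: 13 steps (1 to 22); compounds 2, 8, 11 and 20 are bought and enter directly.

**Steps most likely to fail, with fallbacks**

Step 6 (aldol). The enolate carries a hindered 2,6-disubstituted aryloxy group and the aldehyde is electron-rich, so conversion or facial selectivity may be poor. The fallback sets out from acid 7 and comes back at diol 15. Acid 7 is coupled (EDC·HCl, DMAP, CH2Cl2) with (S)-4-benzylthiazolidine-2-thione to give (S)-4-benzyl-3-{2-[4-bromo-2-methoxy-6-(methoxymethoxy)phenoxy]acetyl}thiazolidine-2-thione F1. Its chlorotitanium enolate (TiCl4 1.05 equiv, i-Pr2NEt 1.1 equiv, N-methyl-2-pyrrolidinone 1 equiv, CH2Cl2, −78 to 0 °C) adds to 11 through the non-chelated transition state. This gives the same syn sense, (S)-4-benzyl-3-{(2S,3R)-2-[4-bromo-2-methoxy-6-(methoxymethoxy)phenoxy]-3-hydroxy-3-(3,4,5-trimethoxyphenyl)propanoyl}thiazolidine-2-thione F2. NaBH4 (THF/EtOH, 0 °C) then displaces the thione auxiliary directly to give 15.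

Step 11 (ring closure). The trans/cis ratio may be modest, or the cation may eliminate to an enol ether and erode the methyl-bearing centre. The fallback sets out from 17 and comes back at 19, replacing the SN1 closure by two stereospecific inversions. Mitsunobu esterification of 17 (4-nitrobenzoic acid, PPh3, DIAD, THF, 0 °C to rt) inverts the carbinol to (1S,2R)-2-[4-bromo-2-methoxy-6-(methoxymethoxy)phenoxy]-1-(3,4,5-trimethoxyphenyl)propyl 4-nitrobenzoate F3. Methanolysis (K2CO3, MeOH, rt) gives (1S,2R)-2-[4-bromo-2-methoxy-6-(methoxymethoxy)phenoxy]-1-(3,4,5-trimethoxyphenyl)propan-1-ol F4. Brief MOM removal (3 M aq. HCl, THF, rt) gives 5-bromo-2-{[(1S,2R)-1-hydroxy-1-(3,4,5-trimethoxyphenyl)propan-2-yl]oxy}-3-methoxyphenol F5. Intramolecular Mitsunobu etherification (PPh3, DIAD, THF, 0 °C) then closes the ring with SN2 inversion at the benzylic carbon, giving trans 19.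

Step 12 (Heck). Oxidative addition of zerovalent palladium to the electron-rich bromide may be sluggish and give protodebromination. The fallback sets out from 19 and comes back at 21. Bromine–lithium exchange (n-BuLi, THF, −78 °C) and a DMF quench give (2R,3R)-8-methoxy-2-methyl-3-(3,4,5-trimethoxyphenyl)-2,3-dihydro-1,4-benzodioxine-6-carbaldehyde F6. Horner–Wadsworth–Emmons olefination with trimethyl phosphonoacetate (NaH, THF, 0 °C to rt) then gives the (E)-ester 21.

**Further compounds**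
F1 | step 6 | (S)-4-benzyl-3-{2-[4-bromo-2-methoxy-6-(methoxymethoxy)phenoxy]acetyl}thiazolidine-2-thione | S=C1SC[C@H](Cc2ccccc2)N1C(=O)COc1c(OC)cc(Br)cc1OCOC
F2 | step 6 | (S)-4-benzyl-3-{(2S,3R)-2-[4-bromo-2-methoxy-6-(methoxymethoxy)phenoxy]-3-hydroxy-3-(3,4,5-trimethoxyphenyl)propanoyl}thiazolidine-2-thione | S=C1SC[C@H](Cc2ccccc2)N1C(=O)[C@@H](Oc1c(OC)cc(Br)cc1OCOC)[C@H](O)c1cc(OC)c(OC)c(OC)c1
F3 | step 11 | (1S,2R)-2-[4-bromo-2-methoxy-6-(methoxymethoxy)phenoxy]-1-(3,4,5-trimethoxyphenyl)propyl 4-nitrobenzoate | COc1cc([C@H](OC(=O)c2ccc(cc2)[N+](=O)[O-])[C@@H](C)Oc2c(OC)cc(Br)cc2OCOC)cc(OC)c1OC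
F4 | step 11 | (1S,2R)-2-[4-bromo-2-methoxy-6-(methoxymethoxy)phenoxy]-1-(3,4,5-trimethoxyphenyl)propan-1-ol | COc1cc([C@H](O)[C@@H](C)Oc2c(OC)cc(Br)cc2OCOC)cc(OC)c1OC
F5 | step 11 | 5-bromo-2-{[(1S,2R)-1-hydroxy-1-(3,4,5-trimethoxyphenyl)propan-2-yl]oxy}-3-methoxyphenol | COc1cc([C@H](O)[C@@H](C)Oc2c(OC)cc(Br)cc2O)cc(OC)c1OC
F6 | step 12 | (2R,3R)-8-methoxy-2-methyl-3-(3,4,5-trimethoxyphenyl)-2,3-dihydro-1,4-benzodioxine-6-carbaldehyde | COc1cc([C@H]2Oc3cc(C=O)cc(OC)c3O[C@@H]2C)cc(OC)c1OC
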